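The route rests on cutting the C5–C10 bond (elemane locants) between the quaternary ring carbon C10 (vinyl C1=C2, C14H2OAc) and C5. In the cyclohexane the array C2=C1–C10–C5–C6(O) is a γ,δ-unsaturated carboxyl unit. C14–C10–C9–C8–C7, with its 1,4-oxygens, maps onto (S)-5-(hydroxymethyl)butyrolactone. One dienolate Ireland–Claisen shift therefore forges C5–C10, sets both stereocentres and releases the vinyl and isopropenyl groups, closing no ring. Its precursor is the 3-methylbut-2-enoate of an (E)-α-(2-hydroxyethylidene)lactone whose trityloxymethyl arm blocks one face. The lactone is then transposed to C6/C14, and the cyclohexane and α-methylene lactone close late by C6–C7 allylation.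

Key step: step 6

Remark on the chemistry: atoms carry the elemane locants of the target in all compounds. Centres that are destroyed or made irrelevant later (C1 and C10 in 5 and 6, the lactol or acetal carbon C6, the carbinol C7 in 23 and 24) are carried as mixtures and drawn without descriptor. Commercial LDA solution is assumed.

Step 1
Reactants: 1 (S)-5-(hydroxymethyl)dihydrofuran-2(3H)-one
Product: 2 (S)-5-(trityloxymethyl)dihydrofuran-2(3H)-one
Conditions: TrCl, pyridine, DMAP (cat.), CH2Cl2, rt
Reagents that add atoms: trityl chloride ClC(c1ccccc1)(c1ccccc1)c1ccccc1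
Why: O-Tritylation of the only hydroxyl group is routine, leaves the bought C8 centre (S) untouched and installs the bulky arm that later shields one lactone face.

Step 2
Reactants: 2 (S)-5-(trityloxymethyl)dihydrofuran-2(3H)-one; 3 (tert-butyldimethylsilyloxy)acetaldehyde
Product: 5 (5S)-3-[2-(tert-butyldimethylsilyloxy)-1-hydroxyethyl]-5-(trityloxymethyl)dihydrofuran-2(3H)-one (diastereomer mixture), via lithium enolate 4 (not isolated)
Conditions: LDA (1.1 equiv), THF, −78 °C; 3, −78 °C; AcOH quench at −78 °C
Reagents that add atoms: lithium diisopropylamide [Li+].CC(C)[N-]C(C)C (lithium, held only by 4)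
Why: Lithium enolate aldol addition at C10, the only acidic site of 2, joins C10 to C1, and the two new centres need no control because both become sp2 in step 3.

Step 3
Reactants: 5 aldol adduct
Product: 7 (S,E)-3-[2-(tert-butyldimethylsilyloxy)ethylidene]-5-(trityloxymethyl)dihydrofuran-2(3H)-one, via mesylate 6 (not isolated)
Conditions: MsCl, Et3N, CH2Cl2, 0 °C; then DBU, 0 °C → rt
Reagents that add atoms: methanesulfonyl chloride CS(=O)(=O)Cl (held only by 6)
Why: Mesylation followed by E1cB elimination gives the conjugated alkylidene lactone, the reversible enolate pathway with DBU favouring the E isomer in which C2 lies cis to C9 and away from the carbonyl group, and any Z isomer is removed by chromatography because this geometry is translated into C5 in step 6.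

Step 4
Reactants: 7 silyl-protected (E)-alkylidene lactone
Product: 8 (S,E)-3-(2-hydroxyethylidene)-5-(trityloxymethyl)dihydrofuran-2(3H)-one
Conditions: HF·pyridine, excess pyridine, THF, 0 °C → rt
Reagents that add atoms: none
Why: Fluoride-driven Si–O cleavage with pyridine-buffered HF frees the primary allylic alcohol while the acid-labile trityl ether and the base-sensitive alkylidene lactone are spared, and the E geometry keeps the new hydroxyl group from lactonising onto C14.

Step 5
Reactants: 8 (E)-allylic alcohol; 9 3-methylbut-2-enoyl chloride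
Product: 10 (E)-2-[(5S)-2-oxo-5-(trityloxymethyl)dihydrofuran-3(2H)-ylidene]ethyl 3-methylbut-2-enoate
Conditions: 9 (1.3 equiv), pyridine, DMAP (cat.), CH2Cl2, 0 °C
Reagents that add atoms: none
Why: DMAP-catalysed acylation of a primary allylic alcohol with an acid chloride is routine, pyridine being too weak a base to drive much vinylketene formation, and any 3-methylbut-3-enoate formed that way enters step 6 through the same dienolate.

Step 6
Reactants: 10 allylic 3-methylbut-2-enoate
Product: 14 (2S)-3-methyl-2-[(3R,5S)-2-oxo-5-(trityloxymethyl)-3-vinyltetrahydrofuran-3-yl]but-3-enoic acid (5S,8S,10R), via lithium dienolate 11 (not isolated), via silyl ketene acetal 12 (not isolated), via trimethylsilyl ester 13 (not isolated)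
Conditions: TMSCl/Et3N (premixed, 3 equiv), THF, −78 °C, slow addition of LDA (1.3 equiv); −78 °C → rt, then 50 °C; aq. citric acid work-up
Reagents that add atoms: lithium diisopropylamide [Li+].CC(C)[N-]C(C)C (lithium, held only by 11); chlorotrimethylsilane C[Si](C)(C)Cl (held only by 12 and 13)
Why: Proposed new method: LDA bound to the carbonyl oxygen of the s-cis senecioate takes a proton from the methyl group cis to that carbonyl, TMSCl already present traps dienolate 11 on oxygen as the (Z)-silyl ketene acetal 12 (isopropenyl cis to OSi), and on warming 12 undergoes a concerted chair [3,3] shift in which C5 bonds to C10 while the C2–O bond breaks and the alkene moves to C1=C2. The closest known reaction type is the deconjugative Ireland–Claisen rearrangement of allyl 3-methylbut-2-enoates, which also builds quaternary carbons at trisubstituted alkene termini, and Claisen shifts onto the α-carbon of γ-hydroxy enoates are known under neutral orthoester conditions; what is untested is an α-alkylidene lactone as allyl partner under amide-base conditions. No ring is closed, the lactone serving only as a rigid template. C10 is set by facial control, because the ketene acetal can reach the flat alkylidene lactone only on the face opposite the CH2OTr arm on C8, which places C5 trans and the new vinyl group cis to that arm. C5 is set by the chair, in which the E alkene holds C9 axial and C14 equatorial and the Z ketene acetal holds the isopropenyl group equatorial, and this pairing gives the (5S,10R) relation of 14 that matches the target. The step needs site-selective deprotonation, which is secured because C10 carries no hydrogen, the C2 hydrogens lie trans to the lactone carbonyl and out of reach of a carbonyl-bound amide, and the internal quench never lets free dienolate build up next to the acceptor alkene.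

Step 7
Reactants: 14 Claisen acid
Product: 17 (3S,4R)-4-[(2S)-2-hydroxy-3-(trityloxy)propyl]-3-(prop-1-en-2-yl)-4-vinyldihydrofuran-2(3H)-one, via lithium carboxylate 15 (not isolated), via dihydroxy acid 16 (not isolated)
Conditions: LiEt3BH (3.3 equiv), THF, −78 → 0 °C; then AcOH/H2O, rt
Reagents that add atoms: lithium triethylborohydride [Li+].CC[BH-](CC)CC (lithium held only by 15, otherwise hydride only)
Why: Chemoselective hydride reduction of a lactone beside a carboxylate salt followed by acid-induced γ-lactonisation: the first equivalent of LiEt3BH converts the acid into the inert carboxylate 15, two more reduce the hindered C14 lactone to the diol, the only boron by-product is Et3B, which cannot hydroborate the vinyl or isopropenyl group as borane residues from LiBH4 could, and on acidification acid 16 closes onto the primary C14 hydroxyl group (five-membered ring, gem-dialkyl effect) rather than onto C8–OH, no stereocentre being touched.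

Step 8
Reactants: 17 transposed C6/C14 γ-lactone
Product: 18 (3S,4R)-3-(prop-1-en-2-yl)-4-[(2S)-2-(triisopropylsilyloxy)-3-(trityloxy)propyl]-4-vinyldihydrofuran-2(3H)-one
Conditions: TIPSOTf, 2,6-lutidine, CH2Cl2, −20 → 0 °C
Reagents that add atoms: triisopropylsilyl triflate CC(C)[Si](C(C)C)(C(C)C)OS(=O)(=O)C(F)(F)F
Why: Silylation of the secondary C8 alcohol with a silyl triflate under lutidine buffering spares the trityl ether, and TIPS is chosen because it outlasts the acidic methanol of step 10, the amine of step 12 and the aqueous acid of step 14, resists 1,2-migration and cannot chelate a metal in step 15.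

Step 9
Reactants: 18 silylated lactone
Product: 19 (3S,4R)-3-(prop-1-en-2-yl)-4-[(2S)-2-(triisopropylsilyloxy)-3-(trityloxy)propyl]-4-vinyltetrahydrofuran-2-ol (anomers)
Conditions: i-Bu2AlH (1.2 equiv), toluene, −78 °C; aq. potassium sodium tartrate
Reagents that add atoms: none
Why: Half-reduction of a γ-lactone with i-Bu2AlH stops at the aluminium hemiacetal at −78 °C and gives after work-up the lactol that masks the epimerisable, conjugation-prone C6 aldehyde, with C5 untouched.

Step 10
Reactants: 19 lactol
Product: 20 (2S)-3-[(3R,4S)-5-methoxy-4-(prop-1-en-2-yl)-3-vinyltetrahydrofuran-3-yl]-2-(triisopropylsilyloxy)propan-1-ol (anomers)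
Conditions: CSA (cat.), MeOH/CH2Cl2, 0 °C → rt
Reagents that add atoms: methanol CO
Why: Acid-catalysed acetalisation of the lactol and methanolysis of the trityl ether proceed under the same mild conditions, which a secondary TIPS ether and both alkenes tolerate, so that C6 is locked as methyl acetal and the C7 hydroxyl group is released in one operation.

Step 11
Reactants: 20 primary alcohol
Product: 21 (2S)-3-[(3R,4S)-5-methoxy-4-(prop-1-en-2-yl)-3-vinyltetrahydrofuran-3-yl]-2-(triisopropylsilyloxy)propanal (anomers)
Conditions: Dess–Martin periodinane, CH2Cl2, 0 °C → rt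
Reagents that add atoms: none
Why: Dess–Martin oxidation turns the primary alcohol into the α-silyloxy aldehyde under non-enolising conditions, so the C8 centre is kept, and the aldehyde is used at once.

Step 12
Reactants: 21 C7 aldehyde; 22 methyl acrylate
Product: 23 methyl (4S)-3-hydroxy-5-[(3R,4S)-5-methoxy-4-(prop-1-en-2-yl)-3-vinyltetrahydrofuran-3-yl]-2-methylidene-4-(triisopropylsilyloxy)pentanoate (C7 carbinol epimers)
Conditions: 22 (excess, neat), quinuclidine (0.5 equiv), MeOH (1 equiv), 0 °C → rt
Reagents that add atoms: none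
Why: Morita–Baylis–Hillman reaction, in which the inductively activated α-silyloxy aldehyde is a comparatively fast acceptor and the strong nucleophile quinuclidine with methanol as proton shuttle keeps the contact time short enough to protect C8 from epimerisation; both C7 carbinol epimers are used because C7 becomes sp2 in step 13.

Step 13
Reactants: 23 Morita–Baylis–Hillman adduct
Product: 25 methyl (2Z,4S)-2-(bromomethyl)-5-[(3R,4S)-5-methoxy-4-(prop-1-en-2-yl)-3-vinyltetrahydrofuran-3-yl]-4-(triisopropylsilyloxy)pent-2-enoate, via alkoxysulfonium bromide 24 (not isolated)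
Conditions: NBS/Me2S (premixed, Me2S in slight excess), CH2Cl2, 0 °C; then 23, 0 °C → rt
Reagents that add atoms: N-bromosuccinimide O=C1CCC(=O)N1Br (bromine); dimethyl sulfide CSC (held only by 24)
Why: SN2' bromination of a Morita–Baylis–Hillman alcohol through its alkoxysulfonium salt, where bromide attacks C13 and allylic strain places C8 trans to the ester so that both carbinol epimers converge on the Z bromide, the premixed reagent leaving no free NBS to attack the isopropenyl group and no acid to open the acetal.

Step 14
Reactants: 25 bromide with methyl acetal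
Product: 26 methyl (2Z,4S)-2-(bromomethyl)-5-[(3R,4S)-5-hydroxy-4-(prop-1-en-2-yl)-3-vinyltetrahydrofuran-3-yl]-4-(triisopropylsilyloxy)pent-2-enoate (anomers)
Conditions: AcOH/THF/H2O (3:1:1), 35–40 °C
Reagents that add atoms: water O
Why: Mild aqueous-acid hydrolysis of a 2-methoxytetrahydrofuran acetal frees the lactol under conditions to which the secondary TIPS ether and the electron-poor primary allylic bromide are inert, and bromination had to come first because the sulfonium reagent would oxidise a free lactol.

Step 15
Reactants: 26 bromide with free lactol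
Product: 29 (5S,6R,7S,8S,10R)-14-hydroxy-8-(triisopropylsilyloxy)elema-1,3,11(13)-trien-12,6-olide (trans-fused lactone), via allylindium dibromide 27 (not isolated), via hydroxy ester 28 (not isolated)
Conditions: In powder (2 equiv), THF/H2O (1:1), 0.005 M, rt; then TsOH·H2O (cat.), CH2Cl2, rt
Reagents that add atoms: indium [In] (held only by 27)
Why: Intramolecular indium Barbier allylation of a lactol-masked aldehyde (γ-attack of C7 on C6, six-membered carbocycle) followed by acid-catalysed 5-exo-trig lactonisation; since a closed chair of the Z allylmetal itself would lead to the cis lactone, the step relies on the fast 1,3-metal shift of allylindium 27 while the aldehyde is released only slowly from the lactol, so that closure can choose the trans-decalin-like transition state of the E form with C4, O6, C11 and O8 all equatorial, the cis alternative having to hold the metal-bound O6 axial against the axial C14H2OH on C10, and this sets C6 (R) and C7 with H6 and H7 trans-diaxial.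

Step 16
Reactants: 29 silylated tricarbocyclic lactone
Product: 30 (5S,6R,7R,8S,10R)-8,14-dihydroxyelema-1,3,11(13)-trien-12,6-olide
Conditions: HF·pyridine, MeCN, 0 °C → rt
Reagents that add atoms: none
Why: Desilylation with HF·pyridine works under weakly acidic conditions, which avoids the conjugate addition to the α-methylene lactone and the O8-to-C12 translactonisation that basic fluoride could trigger.

Step 17
Reactants: 30 diol
Product: 31 (5S,6R,7R,8S,10R)-8,14-diacetoxyelema-1,3,11(13)-trien-12,6-olide
Conditions: Ac2O, pyridine, DMAP (cat.), CH2Cl2, 0 °C → rt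
Reagents that add atoms: acetic anhydride CC(=O)OC(C)=O
Why: DMAP-catalysed acetylation esterifies the secondary C8 and the neopentyl primary C14 hydroxyl groups together and quickly enough that the free C8 alcohol does not migrate onto the lactone carbonyl.

Step 18
Reactants: 31 diacetate with isopropenyl group
Product: 32 (5S,6R,7R,8S,10R)-8,14-diacetoxy-15-hydroxyelema-1,3,11(13)-trien-12,6-olide
Conditions: SeO2 (0.5 equiv), t-BuOOH (3 equiv), CH2Cl2, 0 °C → rt
Reagents that add atoms: selenium dioxide O=[Se]=O (oxygen carrier); tert-butyl hydroperoxide CC(C)(C)OO (terminal oxygen source)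
Why: SeO2 allylic oxidation (ene reaction then [2,3]-sigmatropic shift) can only engage the isopropenyl group, since the vinyl group has no allylic hydrogen (C10 is quaternary) and the methylene lactone is electron-poor, and it takes the open methyl group rather than the hindered C5 methine, giving the allylic alcohol together with some enal 33.

Step 19
Reactants: 32 allylic alcohol (crude, with any 33)
Product: 33 (5R,6R,7R,8S,10R)-8,14-diacetoxy-15-oxoelema-1,3,11(13)-trien-12,6-olide (CNP0200597.1)
Conditions: Dess–Martin periodinane, CH2Cl2, 0 °C → rt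
Reagents that add atoms: none
Why: Dess–Martin oxidation of the allylic alcohol converges all material on the enal without touching acetates, lactone or stereocentres, C5 changing its descriptor to R only through the priority switch.

Compound list
1 | (S)-5-(hydroxymethyl)dihydrofuran-2(3H)-one | OC[C@@H]1CCC(=O)O1 | starting material
2 | (S)-5-(trityloxymethyl)dihydrofuran-2(3H)-one | O=C1CC[C@@H](COC(c2ccccc2)(c2ccccc2)c2ccccc2)O1 | intermediate
3 | (tert-butyldimethylsilyloxy)acetaldehyde | O=CCO[Si](C)(C)C(C)(C)C | starting material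
4 | lithium enolate of 2 | [Li+].[O-]C1=CC[C@@H](COC(c2ccccc2)(c2ccccc2)c2ccccc2)O1 | intermediate (not isolated)
5 | aldol adduct, (8S), mixture at C10 and C1 | CC(C)(C)[Si](C)(C)OCC(O)C1C[C@@H](COC(c2ccccc2)(c2ccccc2)c2ccccc2)OC1=O | intermediate
6 | C1 mesylate of 5 | CC(C)(C)[Si](C)(C)OCC(OS(C)(=O)=O)C1C[C@@H](COC(c2ccccc2)(c2ccccc2)c2ccccc2)OC1=O | intermediate (not isolated)
7 | (S,E)-3-[2-(tert-butyldimethylsilyloxy)ethylidene]-5-(trityloxymethyl)dihydrofuran-2(3H)-one | CC(C)(C)[Si](C)(C)OC/C=C1\C[C@@H](COC(c2ccccc2)(c2ccccc2)c2ccccc2)OC1=O | intermediate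
8 | (S,E)-3-(2-hydroxyethylidene)-5-(trityloxymethyl)dihydrofuran-2(3H)-one | OC/C=C1\C[C@@H](COC(c2ccccc2)(c2ccccc2)c2ccccc2)OC1=O | intermediate
9 | 3-methylbut-2-enoyl chloride | CC(C)=CC(Cl)=O | starting material
10 | allylic 3-methylbut-2-enoate of 8 | CC(C)=CC(=O)OC/C=C1\C[C@@H](COC(c2ccccc2)(c2ccccc2)c2ccccc2)OC1=O | intermediate
11 | lithium dienolate of 10 (isopropenyl cis to OLi) | [Li+].C=C(C)/C=C(\[O-])OC/C=C1\C[C@@H](COC(c2ccccc2)(c2ccccc2)c2ccccc2)OC1=O | intermediate (not isolated)
12 | (Z)-trimethylsilyl ketene acetal | C=C(C)/C=C(\O[Si](C)(C)C)OC/C=C1\C[C@@H](COC(c2ccccc2)(c2ccccc2)c2ccccc2)OC1=O | intermediate (not isolated)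
13 | trimethylsilyl ester of 14 | C=C[C@]1(C[C@@H](COC(c2ccccc2)(c2ccccc2)c2ccccc2)OC1=O)[C@H](C(C)=C)C(=O)O[Si](C)(C)C | intermediate (not isolated)
14 | Claisen acid (5S,8S,10R) | C=C[C@]1(C[C@@H](COC(c2ccccc2)(c2ccccc2)c2ccccc2)OC1=O)[C@H](C(C)=C)C(O)=O | intermediate
15 | lithium carboxylate of 14 | [Li+].C=C[C@]1(C[C@@H](COC(c2ccccc2)(c2ccccc2)c2ccccc2)OC1=O)[C@H](C(C)=C)C([O-])=O | intermediate (not isolated)
16 | (2S,3R)-3-(hydroxymethyl)-3-[(2S)-2-hydroxy-3-(trityloxy)propyl]-2-(prop-1-en-2-yl)pent-4-enoic acid | C=C[C@](CO)(C[C@H](O)COC(c1ccccc1)(c1ccccc1)c1ccccc1)[C@H](C(C)=C)C(O)=O | intermediate (not isolated)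
17 | transposed C6/C14 γ-lactone, C8–OH free (5S,8S,10R) | C=C[C@]1(COC(=O)[C@H]1C(C)=C)C[C@H](O)COC(c2ccccc2)(c2ccccc2)c2ccccc2 | intermediate
18 | TIPS ether of 17 | C=C[C@]1(COC(=O)[C@H]1C(C)=C)C[C@H](O[Si](C(C)C)(C(C)C)C(C)C)COC(c2ccccc2)(c2ccccc2)c2ccccc2 | intermediate
19 | C6 lactol (anomers) | C=C[C@]1(COC(O)[C@H]1C(C)=C)C[C@H](O[Si](C(C)C)(C(C)C)C(C)C)COC(c2ccccc2)(c2ccccc2)c2ccccc2 | intermediate
20 | C6 methyl acetal, C7–OH free (anomers) | C=C[C@]1(COC(OC)[C@H]1C(C)=C)C[C@H](O[Si](C(C)C)(C(C)C)C(C)C)CO | intermediate
21 | C7 aldehyde with C6 methyl acetal (anomers) | C=C[C@]1(COC(OC)[C@H]1C(C)=C)C[C@H](O[Si](C(C)C)(C(C)C)C(C)C)C=O | intermediate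
22 | methyl acrylate | C=CC(=O)OC | starting material
23 | Morita–Baylis–Hillman adduct (C7 epimers) | C=C[C@]1(COC(OC)[C@H]1C(C)=C)C[C@H](O[Si](C(C)C)(C(C)C)C(C)C)C(O)C(=C)C(=O)OC | intermediate
24 | C7 alkoxy(dimethyl)sulfonium bromide of 23 | C=C[C@]1(COC(OC)[C@H]1C(C)=C)C[C@H](O[Si](C(C)C)(C(C)C)C(C)C)C(O[S+](C)C)C(=C)C(=O)OC.[Br-] | intermediate (not isolated)
25 | (Z)-2-(bromomethyl)enoate with methyl acetal | C=C[C@]1(COC(OC)[C@H]1C(C)=C)C[C@H](O[Si](C(C)C)(C(C)C)C(C)C)/C=C(\CBr)C(=O)OC | intermediate
26 | (Z)-2-(bromomethyl)enoate with free lactol | C=C[C@]1(COC(O)[C@H]1C(C)=C)C[C@H](O[Si](C(C)C)(C(C)C)C(C)C)/C=C(\CBr)C(=O)OC | intermediate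
27 | allylindium dibromide in its open hydroxy aldehyde form (alkene geometry fluxional) | C=C[C@](CO)(C[C@H](O[Si](C(C)C)(C(C)C)C(C)C)C=C(C[In](Br)Br)C(=O)OC)[C@@H](C=O)C(C)=C | intermediate (not isolated)
28 | cyclohexane hydroxy ester, equatorial C6–OH and C7–C(=CH2)CO2Me (5S,6R,7S,8S,10R) | C=C[C@]1(CO)C[C@H](O[Si](C(C)C)(C(C)C)C(C)C)[C@@H](C(=C)C(=O)OC)[C@H](O)[C@H]1C(C)=C | intermediate (not isolated)
29 | 14-hydroxy-8-(triisopropylsilyloxy)elema-1,3,11(13)-trien-12,6-olide (5S,6R,7S,8S,10R) | C=C[C@]1(CO)C[C@H](O[Si](C(C)C)(C(C)C)C(C)C)[C@H]2C(=C)C(=O)O[C@@H]2[C@H]1C(C)=C | intermediate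
30 | 8,14-dihydroxyelema-1,3,11(13)-trien-12,6-olide (5S,6R,7R,8S,10R) | C=C[C@]1(CO)C[C@H](O)[C@H]2C(=C)C(=O)O[C@@H]2[C@H]1C(C)=C | intermediate
31 | 8,14-diacetoxyelema-1,3,11(13)-trien-12,6-olide (5S,6R,7R,8S,10R) | C=C[C@]1(COC(C)=O)C[C@H](OC(C)=O)[C@H]2C(=C)C(=O)O[C@@H]2[C@H]1C(C)=C | intermediate
32 | 8,14-diacetoxy-15-hydroxyelema-1,3,11(13)-trien-12,6-olide (5S,6R,7R,8S,10R) | C=C[C@]1(COC(C)=O)C[C@H](OC(C)=O)[C@H]2C(=C)C(=O)O[C@@H]2[C@H]1C(=C)CO | intermediate
33 | 8,14-diacetoxy-15-oxoelema-1,3,11(13)-trien-12,6-olide (5R,6R,7R,8S,10R), CNP0200597.1 | C=C[C@]1(COC(C)=O)C[C@H](OC(C)=O)[C@H]2C(=C)C(=O)O[C@@H]2[C@H]1C(=C)C=O | target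

Total step count: 19. Longest linear sequence: 19 steps (1 → 33); 3, 9 and 22 are bought and enter directly.

Steps most likely to fail

1. Step 6 (carries the label).
- **What may go wrong:** the amide may deprotonate C2 or add in conjugate fashion to the acceptor alkene. The carboxylate may be lost by base-induced 1,4-elimination. The carbonyl group on the bond-forming terminus may slow the shift so that the silyl ketene acetal decays first. A boat pathway or attack on the shielded face may erode the C5/C10 control.
- **Fallback (known chemistry, non-acceptor template):** it sets out from 8 and removes the acceptor character before the rearrangement while keeping the ring and its CH2OTr arm. i-Bu2AlH (−78 °C) would give the alkylidene lactol diol F1, and a trace of PPTS in methanol the methyl acetal alcohol F2. The anomer with OMe on the CH2OTr face is taken on and the other is re-equilibrated. Acylation with 9 gives the senecioate F3, now an ordinary trisubstituted allylic ester. For such esters the dienolate Ireland–Claisen rearrangement with quaternary-centre formation is established. LDA with TMSCl present leads through the lithium dienolate F4, the silyl ketene acetal F5 and the silyl ester F6 to the acetal acid F7. Aqueous acetic acid at rt frees the lactol acid F8, NaBH4 in THF/aq. NaOH reduces C14 to give 16, and acidification rejoins the route at 17.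

2. Step 15.
- **What may go wrong:** ring closure may outrun the metal shift, so that the Z allylindium reacts through its own closed chair and the ring fusion comes out cis (C6 inverted). Protonolysis of the allylindium while the aldehyde rests as lactol, or reductive 1,4-loss of the silyloxy group, may consume material.
- **Fallback (different oxidation level at C12, lactone made by oxidation):** it sets out from 25. i-Bu2AlH (CH2Cl2, −78 °C) would reduce the ester to the bromo allylic alcohol F9, and aqueous acetic acid frees the bromo lactol F10. Indium in THF/H2O gives the allylindium F11, in which the two C11 substituents (CH2In, CH2OH) are of like size. No built-in preference for the Z form then remains, and the known anti preference of allylindium reagents with bulky γ-substituents operates. Closure gives the triol F12 with equatorial O6 and C11. MnO2 oxidises only the allylic C12 alcohol, through the methylene lactol F13, and the route is rejoined at 29.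

3. Step 12.
- **What may go wrong:** addition to the hindered α-branched aldehyde may be sluggish, and long exposure to the amine may epimerise C8 or move the silyl group.
- **Fallback (stoichiometric Michael–aldol instead of amine catalysis):** it sets out from 21 and 22. PhSeLi (THF, −78 °C) adds to 22 to give the lithium ester enolate F14. Aldehyde 21 traps this within minutes at −78 °C as the selanyl aldol F15 (AcOH quench). H2O2/pyridine (CH2Cl2, 0 °C) gives the selenoxide F16, whose syn elimination rejoins the route at 23.

Further compounds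
F1 | step 6 | (E)-3-(2-hydroxyethylidene)-5-(trityloxymethyl)tetrahydrofuran-2-ol, (8S), anomers | OC/C=C1\C[C@@H](COC(c2ccccc2)(c2ccccc2)c2ccccc2)OC1O
F2 | step 6 | (E)-2-[2-methoxy-5-(trityloxymethyl)dihydrofuran-3(2H)-ylidene]ethanol, (8S) | OC/C=C1\C[C@@H](COC(c2ccccc2)(c2ccccc2)c2ccccc2)OC1OC
F3 | step 6 | 3-methylbut-2-enoate of F2 | CC(C)=CC(=O)OC/C=C1\C[C@@H](COC(c2ccccc2)(c2ccccc2)c2ccccc2)OC1OC
F4 | step 6 | lithium dienolate of F3 | [Li+].C=C(C)/C=C(\[O-])OC/C=C1\C[C@@H](COC(c2ccccc2)(c2ccccc2)c2ccccc2)OC1OC
F5 | step 6 | (Z)-trimethylsilyl ketene acetal of F3 | C=C(C)/C=C(\O[Si](C)(C)C)OC/C=C1\C[C@@H](COC(c2ccccc2)(c2ccccc2)c2ccccc2)OC1OC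
F6 | step 6 | trimethylsilyl ester of F7 | C=C[C@]1(C[C@@H](COC(c2ccccc2)(c2ccccc2)c2ccccc2)OC1OC)[C@H](C(C)=C)C(=O)O[Si](C)(C)C
F7 | step 6 | Claisen acid with C14 methyl acetal (5S,8S,10R) | C=C[C@]1(C[C@@H](COC(c2ccccc2)(c2ccccc2)c2ccccc2)OC1OC)[C@H](C(C)=C)C(O)=O
F8 | step 6 | Claisen acid with C14 lactol (5S,8S,10R) | C=C[C@]1(C[C@@H](COC(c2ccccc2)(c2ccccc2)c2ccccc2)OC1O)[C@H](C(C)=C)C(O)=O
F9 | step 15 | (Z)-2-(bromomethyl)allylic alcohol with C6 methyl acetal | C=C[C@]1(COC(OC)[C@H]1C(C)=C)C[C@H](O[Si](C(C)C)(C(C)C)C(C)C)/C=C(\CBr)CO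
F10 | step 15 | (Z)-2-(bromomethyl)allylic alcohol with free C6 lactol | C=C[C@]1(COC(O)[C@H]1C(C)=C)C[C@H](O[Si](C(C)C)(C(C)C)C(C)C)/C=C(\CBr)CO
F11 | step 15 | allylindium dibromide of F10 in its open hydroxy aldehyde form | C=C[C@](CO)(C[C@H](O[Si](C(C)C)(C(C)C)C(C)C)C=C(C[In](Br)Br)CO)[C@@H](C=O)C(C)=C
F12 | step 15 | cyclohexane 6,12,14-triol with equatorial O6 and C11 | C=C[C@]1(CO)C[C@H](O[Si](C(C)C)(C(C)C)C(C)C)[C@@H](C(=C)CO)[C@H](O)[C@H]1C(C)=C
F13 | step 15 | trans-fused α-methylene lactol (C12 anomers) | C=C[C@]1(CO)C[C@H](O[Si](C(C)C)(C(C)C)C(C)C)[C@H]2C(=C)C(O)O[C@@H]2[C@H]1C(C)=C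
F14 | step 12 | lithium enolate of methyl 3-(phenylselanyl)propanoate | [Li+].[O-]C(OC)=CC[Se]c1ccccc1
F15 | step 12 | α-(phenylselanylmethyl) β-hydroxy ester (mixture at C7 and C11) | C=C[C@]1(COC(OC)[C@H]1C(C)=C)C[C@H](O[Si](C(C)C)(C(C)C)C(C)C)C(O)C(C[Se]c1ccccc1)C(=O)OC
F16 | step 12 | selenoxide of F15 | C=C[C@]1(COC(OC)[C@H]1C(C)=C)C[C@H](O[Si](C(C)C)(C(C)C)C(C)C)C(O)C(C[Se](=O)c1ccccc1)C(=O)OC
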